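**Retrosynthetic overview**

1. Atom labels: naphthalene C1 bears ring C (the 4-hydroxy-2-methoxyphenyl group), C2 the ring D benzyl group, C3 a hydroxyl, C4 hydrogen, C5 and C7 methoxyl, C6 hydroxyl, C8 hydrogen; ring A holds C1–C4, ring B holds C5–C8. The strategy rests on C3: it carries the ring A oxygen and lies between benzylic C4 and the alkene-type carbon C2, so C3 with its oxygen is taken out as carbon monoxide.
2. Last C–C bonds: C3–C4 and C2–C3 are cut together. This leaves CO and an open precursor in which ring B carries C4 as a CH2Cl group and C1=C2 is a tetrasubstituted alkenyl pinacol boronate, boron on C2 and cis to ring B.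
3. The C1–C8a and C2–B bonds come from a copper/palladium syn-arylboration of the ring C–C≡C–CH2–ring D alkyne with B2pin2 and a ring B aryl bromide whose C4 is masked as a silyl ether.
4. The ring B bromide comes from syringol (para-bromination, benzylation, ortho-lithiation/formylation, reduction, silylation). The alkyne comes from 4-bromo-3-methoxyphenol, ethynyltrimethylsilane and 3,4-bis(benzyloxy)benzaldehyde (Sonogashira coupling, acetylide addition, ionic deoxygenation).
5. Ring order: rings B, C and D are bought as benzenes; ring A is the only ring made, in the carbonylative closure; one hydrogenolysis then frees the four phenols.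

Key step: step 14

Assumption: the target SMILES defines no axial configuration at the C1–ring C bond, so this axis is left unresolved, and the propargylic alcohol of the alkyne branch is carried as the racemate because its stereocentre is erased one step later.

**Route**

Step 1
Reactants: 1 2,6-dimethoxyphenol (syringol)
Product: 2 4-bromo-2,6-dimethoxyphenol
Conditions: NBS, NaH (cat.), CHCl3, −45 °C to rt
Reagents that add atoms: N-bromosuccinimide, O=C1CCC(=O)N1Br
Why: Electrophilic aromatic bromination, in which the phenol (as phenoxide with the trace of base) directs bromine to its free para position because both ortho positions are blocked by methoxyl groups.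

Step 2
Reactants: 2 4-bromo-2,6-dimethoxyphenol
Product: 3 2-(benzyloxy)-5-bromo-1,3-dimethoxybenzene
Conditions: BnBr, K2CO3, DMF, rt
Reagents that add atoms: benzyl bromide, BrCc1ccccc1
Why: Williamson ether synthesis on the phenoxide, giving a benzyl ether that matches those of rings C and D so that one hydrogenolysis frees all phenols at the end.

Step 3
Reactants: 3 2-(benzyloxy)-5-bromo-1,3-dimethoxybenzene
Product: 5 3-(benzyloxy)-6-bromo-2,4-dimethoxybenzaldehyde, via ortho-bromoaryllithium 4 (not isolated)
Conditions: LDA, THF, −78 °C; DMF, −78 to 0 °C; H2O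
Reagents that add atoms: N,N-dimethylformamide, CN(C)C=O (formyl carbon and oxygen of 5); lithium diisopropylamide, CC(C)N([Li])C(C)C (lithium of intermediate 4 only)
Why: Directed ortho-metalation, in which the hydrogen flanked by bromine and methoxyl is the most acidic and is removed by the amide base at −78 °C without bromine–lithium exchange (the two such sites are equivalent by symmetry), followed by formylation of the aryllithium with DMF.

Step 4
Reactants: 5 3-(benzyloxy)-6-bromo-2,4-dimethoxybenzaldehyde
Product: 6 [3-(benzyloxy)-6-bromo-2,4-dimethoxyphenyl]methanol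
Conditions: NaBH4, MeOH/THF, 0 °C
Reagents that add atoms: none
Why: Hydride reduction of the aldehyde by NaBH4, which leaves the aryl bromide and the ethers untouched.

Step 5
Reactants: 6 [3-(benzyloxy)-6-bromo-2,4-dimethoxyphenyl]methanol
Product: 7 {[3-(benzyloxy)-6-bromo-2,4-dimethoxyphenyl]methoxy}(tert-butyl)dimethylsilane
Conditions: TBSCl, imidazole, DMF, rt
Reagents that add atoms: tert-butyldimethylsilyl chloride, CC(C)(C)[Si](C)(C)Cl
Why: Silylation of the primary alcohol, which masks the future C4 as a group inert to alkoxide, copper boryl species and zerovalent palladium in step 11.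

Step 6
Reactants: 8 4-bromo-3-methoxyphenol
Product: 9 4-(benzyloxy)-1-bromo-2-methoxybenzene
Conditions: BnBr, K2CO3, DMF, rt
Reagents that add atoms: benzyl bromide, BrCc1ccccc1
Why: Williamson ether synthesis protecting the ring C phenol as a benzyl ether that survives organolithium, acid and cross-coupling steps.

Step 7
Reactants: 9 4-(benzyloxy)-1-bromo-2-methoxybenzene; 10 ethynyltrimethylsilane
Product: 11 {[4-(benzyloxy)-2-methoxyphenyl]ethynyl}trimethylsilane
Conditions: PdCl2(PhCN)2, P(t-Bu)3, CuI, i-Pr2NH, dioxane, rt to 50 °C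
Reagents that add atoms: none
Why: Sonogashira coupling, in which the bulky electron-rich phosphine P(t-Bu)3 allows oxidative addition of the electron-rich, ortho-substituted aryl bromide under mild conditions.

Step 8
Reactants: 11 {[4-(benzyloxy)-2-methoxyphenyl]ethynyl}trimethylsilane
Product: 12 4-(benzyloxy)-1-ethynyl-2-methoxybenzene
Conditions: K2CO3 (cat.), MeOH/THF, rt
Reagents that add atoms: none
Why: Base-catalysed methanolysis of the alkynyl C–Si bond (protodesilylation), which touches nothing else in the molecule.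

Step 9
Reactants: 12 4-(benzyloxy)-1-ethynyl-2-methoxybenzene; 13 3,4-bis(benzyloxy)benzaldehyde
Product: 15 3-[4-(benzyloxy)-2-methoxyphenyl]-1-[3,4-bis(benzyloxy)phenyl]prop-2-yn-1-ol (racemic), via lithium acetylide 14 (not isolated)
Conditions: n-BuLi, THF, −78 °C; then 13, −78 to 0 °C; H2O
Reagents that add atoms: n-butyllithium, [Li]CCCC (lithium of intermediate 14 only)
Why: Deprotonation of the terminal alkyne and 1,2-addition of the acetylide to the aldehyde, which forms the carbinol stereocentre without control (racemate) since it is removed in step 10.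

Step 10
Reactants: 15 3-[4-(benzyloxy)-2-methoxyphenyl]-1-[3,4-bis(benzyloxy)phenyl]prop-2-yn-1-ol
Product: 16 4-(benzyloxy)-1-{3-[3,4-bis(benzyloxy)phenyl]prop-1-yn-1-yl}-2-methoxybenzene
Conditions: Et3SiH, TFA, CH2Cl2, −20 to 0 °C
Reagents that add atoms: none
Why: Ionic hydrogenation, in which acid ionises the propargylic and benzylic alcohol to a cation stabilised by the para-benzyloxy group of ring D and triethylsilane delivers hydride to the carbinol carbon, erasing the stereocentre.

Step 11
Reactants: 16 4-(benzyloxy)-1-{3-[3,4-bis(benzyloxy)phenyl]prop-1-yn-1-yl}-2-methoxybenzene; 7 {[3-(benzyloxy)-6-bromo-2,4-dimethoxyphenyl]methoxy}(tert-butyl)dimethylsilane; 17 bis(pinacolato)diboron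
Product: 18 tert-butyl({3-(benzyloxy)-6-[(1Z)-1-[4-(benzyloxy)-2-methoxyphenyl]-3-[3,4-bis(benzyloxy)phenyl]-2-(4,4,5,5-tetramethyl-1,3,2-dioxaborolan-2-yl)prop-1-en-1-yl]-2,4-dimethoxyphenyl}methoxy)dimethylsilane (boron cis to ring B)
Conditions: CuCl, PCy3, Pd(OAc)2, XPhos, NaOtBu (added in portions), toluene, 50 °C
Reagents that add atoms: none
Why: Cooperative copper/palladium syn-arylboration of an internal aryl–alkyl alkyne, in which a boryl complex of monovalent copper adds syn with boron on the CH2-bearing carbon and copper on the aryl-bearing carbon, and the alkenyl group passes with retention to the arylpalladium bromide formed from 7, so that ring B ends on C1 cis to boron.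

Step 12
Reactants: 18 the silyl ether boronate of step 11
Product: 19 {3-(benzyloxy)-6-[(1Z)-1-[4-(benzyloxy)-2-methoxyphenyl]-3-[3,4-bis(benzyloxy)phenyl]-2-(4,4,5,5-tetramethyl-1,3,2-dioxaborolan-2-yl)prop-1-en-1-yl]-2,4-dimethoxyphenyl}methanol
Conditions: Bu4NF, AcOH (1:1), THF, 0 °C to rt
Reagents that add atoms: none
Why: Fluoride cleavage of the Si–O bond, buffered with acetic acid so that no free alkoxide or excess fluoride attacks the neighbouring pinacol boronate.

Step 13
Reactants: 19 the benzylic alcohol of step 12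
Product: 20 2-[(1Z)-1-[4-(benzyloxy)-2-(chloromethyl)-3,5-dimethoxyphenyl]-1-[4-(benzyloxy)-2-methoxyphenyl]-3-[3,4-bis(benzyloxy)phenyl]prop-1-en-2-yl]-4,4,5,5-tetramethyl-1,3,2-dioxaborolane (used at once)
Conditions: PPh3, NCS, THF, −20 to 0 °C
Reagents that add atoms: N-chlorosuccinimide, O=C1CCC(=O)N1Cl
Why: Appel-type chlorination through an alkoxyphosphonium chloride, whose neutral, cold conditions suit an electron-rich benzylic chloride that ionises easily and leave the alkenyl boronate intact.

Step 14
Reactants: 20 the benzylic chloride boronate of step 13; 21 carbon monoxide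
Product: 23 3-[3,4-bis(benzyloxy)benzyl]-7-(benzyloxy)-4-[4-(benzyloxy)-2-methoxyphenyl]-6,8-dimethoxynaphthalen-2-ol, via keto tautomer 22 (not isolated)
Conditions: Pd(PPh3)4 (10 mol %), K3PO4, H2O (5 equiv), CO (3 bar), dioxane, 80 °C, 0.01 M
Reagents that add atoms: none
Why: Proposed new method: zerovalent palladium adds to the benzylic C–Cl bond of 20, CO inserts into the benzyl–palladium bond (forming C3–C4) to give an arylacetyl complex of divalent palladium, base-assisted transmetalation transfers alkenyl carbon C2 from boron with retention, and reductive elimination from the seven-membered acylpalladacycle forms C2–C3 and releases dienone 22, which enolises to the naphthol. The closest known reaction type is the three-component carbonylative Suzuki–Miyaura ketone synthesis from benzyl halides, CO and organoboronic acids; new here is its intramolecular use with a tetrasubstituted alkenyl pinacol boronate to close a ring. Ring A closes as a six-membered ring by acyl–alkenyl reductive elimination, the cis arrangement of boron and ring B from step 11 holding the acylpalladium within reach of the C–B bond. No stereocentre is formed. The step needs carbonylative coupling to win over direct benzyl–alkenyl coupling (which would give an indene through a six-membered palladacycle) and over hydrolysis of the acylpalladium; the first is secured by the fast CO insertion into benzyl–palladium bonds under CO pressure, the second by high dilution, only a few equivalents of water and the intramolecular delivery of boron.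

Step 15
Reactants: 23 the tetrabenzyl naphthol of step 14
Product: 24 3-(3,4-dihydroxybenzyl)-4-(4-hydroxy-2-methoxyphenyl)-6,8-dimethoxynaphthalene-2,7-diol (locants as in 23; the target)
Conditions: H2 (1 atm), 10% Pd/C, THF/MeOH, rt; work-up under argon
Reagents that add atoms: none
Why: Catalytic hydrogenolysis of the four aryl benzyl ethers, under which the diarylmethane CH2, the methyl ethers and the naphthalene are not reduced.

**Compound list**

1 | 2,6-dimethoxyphenol (syringol) | COc1cccc(OC)c1O | starting material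
2 | 4-bromo-2,6-dimethoxyphenol | COc1cc(Br)cc(OC)c1O | intermediate
3 | 2-(benzyloxy)-5-bromo-1,3-dimethoxybenzene | COc1cc(Br)cc(OC)c1OCc1ccccc1 | intermediate
4 | [3-(benzyloxy)-6-bromo-2,4-dimethoxyphenyl]lithium | [Li]c1c(Br)cc(OC)c(OCc2ccccc2)c1OC | intermediate
5 | 3-(benzyloxy)-6-bromo-2,4-dimethoxybenzaldehyde | O=Cc1c(Br)cc(OC)c(OCc2ccccc2)c1OC | intermediate
6 | [3-(benzyloxy)-6-bromo-2,4-dimethoxyphenyl]methanol | OCc1c(Br)cc(OC)c(OCc2ccccc2)c1OC | intermediate
7 | {[3-(benzyloxy)-6-bromo-2,4-dimethoxyphenyl]methoxy}(tert-butyl)dimethylsilane | CC(C)(C)[Si](C)(C)OCc1c(Br)cc(OC)c(OCc2ccccc2)c1OC | intermediate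
8 | 4-bromo-3-methoxyphenol | COc1cc(O)ccc1Br | starting material
9 | 4-(benzyloxy)-1-bromo-2-methoxybenzene | COc1cc(OCc2ccccc2)ccc1Br | intermediate
10 | ethynyltrimethylsilane | C#C[Si](C)(C)C | starting material
11 | {[4-(benzyloxy)-2-methoxyphenyl]ethynyl}trimethylsilane | COc1cc(OCc2ccccc2)ccc1C#C[Si](C)(C)C | intermediate
12 | 4-(benzyloxy)-1-ethynyl-2-methoxybenzene | COc1cc(OCc2ccccc2)ccc1C#C | intermediate
13 | 3,4-bis(benzyloxy)benzaldehyde | O=Cc1ccc(OCc2ccccc2)c(OCc2ccccc2)c1 | starting material
14 | lithium [4-(benzyloxy)-2-methoxyphenyl]acetylide | COc1cc(OCc2ccccc2)ccc1C#C[Li] | intermediate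
15 | 3-[4-(benzyloxy)-2-methoxyphenyl]-1-[3,4-bis(benzyloxy)phenyl]prop-2-yn-1-ol (racemic) | COc1cc(OCc2ccccc2)ccc1C#CC(O)c1ccc(OCc2ccccc2)c(OCc2ccccc2)c1 | intermediate
16 | 4-(benzyloxy)-1-{3-[3,4-bis(benzyloxy)phenyl]prop-1-yn-1-yl}-2-methoxybenzene | COc1cc(OCc2ccccc2)ccc1C#CCc1ccc(OCc2ccccc2)c(OCc2ccccc2)c1 | intermediate
17 | bis(pinacolato)diboron | CC1(C)OB(OC1(C)C)B1OC(C)(C)C(C)(C)O1 | starting material
18 | tert-butyl({3-(benzyloxy)-6-[(1Z)-1-[4-(benzyloxy)-2-methoxyphenyl]-3-[3,4-bis(benzyloxy)phenyl]-2-(4,4,5,5-tetramethyl-1,3,2-dioxaborolan-2-yl)prop-1-en-1-yl]-2,4-dimethoxyphenyl}methoxy)dimethylsilane | CC(C)(C)[Si](C)(C)OCc1c(OC)c(OCc2ccccc2)c(OC)cc1/C(c1ccc(OCc2ccccc2)cc1OC)=C(/Cc1ccc(OCc2ccccc2)c(OCc2ccccc2)c1)B1OC(C)(C)C(C)(C)O1 | intermediate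
19 | {3-(benzyloxy)-6-[(1Z)-1-[4-(benzyloxy)-2-methoxyphenyl]-3-[3,4-bis(benzyloxy)phenyl]-2-(4,4,5,5-tetramethyl-1,3,2-dioxaborolan-2-yl)prop-1-en-1-yl]-2,4-dimethoxyphenyl}methanol | OCc1c(OC)c(OCc2ccccc2)c(OC)cc1/C(c1ccc(OCc2ccccc2)cc1OC)=C(/Cc1ccc(OCc2ccccc2)c(OCc2ccccc2)c1)B1OC(C)(C)C(C)(C)O1 | intermediate
20 | 2-[(1Z)-1-[4-(benzyloxy)-2-(chloromethyl)-3,5-dimethoxyphenyl]-1-[4-(benzyloxy)-2-methoxyphenyl]-3-[3,4-bis(benzyloxy)phenyl]prop-1-en-2-yl]-4,4,5,5-tetramethyl-1,3,2-dioxaborolane | ClCc1c(OC)c(OCc2ccccc2)c(OC)cc1/C(c1ccc(OCc2ccccc2)cc1OC)=C(/Cc1ccc(OCc2ccccc2)c(OCc2ccccc2)c1)B1OC(C)(C)C(C)(C)O1 | intermediate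
21 | carbon monoxide | [C-]#[O+] | starting material
22 | 3-[3,4-bis(benzyloxy)benzyl]-7-(benzyloxy)-4-[4-(benzyloxy)-2-methoxyphenyl]-6,8-dimethoxynaphthalen-2(1H)-one | O=C1Cc2c(OC)c(OCc3ccccc3)c(OC)cc2C(c2ccc(OCc3ccccc3)cc2OC)=C1Cc1ccc(OCc2ccccc2)c(OCc2ccccc2)c1 | intermediate
23 | 3-[3,4-bis(benzyloxy)benzyl]-7-(benzyloxy)-4-[4-(benzyloxy)-2-methoxyphenyl]-6,8-dimethoxynaphthalen-2-ol | COc1cc(OCc2ccccc2)ccc1-c1c(Cc2ccc(OCc3ccccc3)c(OCc3ccccc3)c2)c(O)cc2c(OC)c(OCc3ccccc3)c(OC)cc12 | intermediate
24 | 3-(3,4-dihydroxybenzyl)-4-(4-hydroxy-2-methoxyphenyl)-6,8-dimethoxynaphthalene-2,7-diol (CNP0000244.0) | COc1cc(O)ccc1-c1c(Cc2ccc(O)c(O)c2)c(O)cc2c(OC)c(O)c(OC)cc12 | target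

**Step count and risks**

Total steps: 15. Longest linear sequence: 10 steps (steps 1–5 then 11–15 from syringol; equally steps 6–10 then 11–15 from 4-bromo-3-methoxyphenol).

Steps most likely to fail:

1. Step 14 (the proposed new method). Boron-to-palladium transfer from the hindered tetrasubstituted boronate may lag, so that the acylpalladium is hydrolysed, or direct coupling without CO may close an indene; the labile benzylic chloride may also ionise before oxidative addition. The fallback uses known chemistry and needs no boron-to-palladium transfer; it sets out from alcohol 19 and returns at 23. Rhodium-hydroxide-catalysed protodeboronation ([Rh(OH)(cod)]2, dioxane/H2O, 90 °C) should replace boron by hydrogen and give the boron-free alkene alcohol F1, whose alkene geometry no longer matters. PPh3/NCS should then give the benzylic chloride F2. Palladium-catalysed hydroxycarbonylation of the benzylic chloride (PdCl2(PPh3)2, CO 1 atm, aqueous NaOH/toluene, Bu4NBr, 60 °C, then HCl) should give the arylacetic acid F3, so C3 still comes from CO. Trifluoroacetic anhydride in CH2Cl2 at 0 °C should turn F3 into its mixed anhydride, which acylates the 1,1-diarylalkene at C2. This is an intramolecular Darzens–Nenitzescu (Friedel–Crafts-type) alkene acylation, the reaction type of the classical 2-tetralone synthesis, with the cation at C1 stabilised by rings B and C. Loss of the C2 proton, enolisation and O-acylation should give the naphthyl trifluoroacetate F4, and K2CO3 in MeOH cleaves this ester to 23.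

2. Step 11. The alkoxide base may isomerise the 1,3-diarylpropyne to an allene before borylcupration, and the coupling of the hindered alkenylcopper with the ortho-substituted arylpalladium may be slow, leaving protoboration products. The fallback separates the two bond formations and avoids strong base; it sets out from alkyne 16 and diboron 17 and returns at 18. A copper-catalysed three-component borylstannylation (Cu(OAc)2, PCy3, Bu3SnOMe, toluene, rt to 50 °C) should give the vicinal boryl stannyl alkene F5, with tin on the aryl-bearing carbon cis to boron. A base-free Stille coupling of the C–Sn bond with bromide 7 (Pd(P(t-Bu)3)2, CuI, NMP, 80 °C) then installs ring B with retention and leaves the pinacol boronate untouched, giving 18.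

3. Step 3. The ortho-bromoaryllithium may lose LiBr to an aryne, or deprotonation may stay incomplete. The fallback replaces metalation by electrophilic substitution; it sets out from 3 and returns at 5. Rieche formylation (Cl2CHOMe, SnCl4, CH2Cl2, −40 to 0 °C) attacks the only type of free ring position, which is ortho to one methoxyl and para to the other, and gives aldehyde 5 directly; the tin Lewis acid at low temperature is chosen to spare the benzyl ether.

**Further compounds**

F1 | step 14 | {3-(benzyloxy)-6-[(1Z)-1-[4-(benzyloxy)-2-methoxyphenyl]-3-[3,4-bis(benzyloxy)phenyl]prop-1-en-1-yl]-2,4-dimethoxyphenyl}methanol | OCc1c(OC)c(OCc2ccccc2)c(OC)cc1/C(c1ccc(OCc2ccccc2)cc1OC)=C/Cc1ccc(OCc2ccccc2)c(OCc2ccccc2)c1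
F2 | step 14 | 4-(benzyloxy)-1-[(1Z)-1-[4-(benzyloxy)-2-methoxyphenyl]-3-[3,4-bis(benzyloxy)phenyl]prop-1-en-1-yl]-2-(chloromethyl)-3,5-dimethoxybenzene | ClCc1c(OC)c(OCc2ccccc2)c(OC)cc1/C(c1ccc(OCc2ccccc2)cc1OC)=C/Cc1ccc(OCc2ccccc2)c(OCc2ccccc2)c1
F3 | step 14 | 2-{3-(benzyloxy)-6-[(1Z)-1-[4-(benzyloxy)-2-methoxyphenyl]-3-[3,4-bis(benzyloxy)phenyl]prop-1-en-1-yl]-2,4-dimethoxyphenyl}acetic acid | OC(=O)Cc1c(OC)c(OCc2ccccc2)c(OC)cc1/C(c1ccc(OCc2ccccc2)cc1OC)=C/Cc1ccc(OCc2ccccc2)c(OCc2ccccc2)c1
F4 | step 14 | 3-[3,4-bis(benzyloxy)benzyl]-7-(benzyloxy)-4-[4-(benzyloxy)-2-methoxyphenyl]-6,8-dimethoxynaphthalen-2-yl trifluoroacetate | COc1cc(OCc2ccccc2)ccc1-c1c(Cc2ccc(OCc3ccccc3)c(OCc3ccccc3)c2)c(OC(=O)C(F)(F)F)cc2c(OC)c(OCc3ccccc3)c(OC)cc12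
F5 | step 11 | tributyl{(1E)-1-[4-(benzyloxy)-2-methoxyphenyl]-3-[3,4-bis(benzyloxy)phenyl]-2-(4,4,5,5-tetramethyl-1,3,2-dioxaborolan-2-yl)prop-1-en-1-yl}stannane | CCCC[Sn](CCCC)(CCCC)/C(c1ccc(OCc2ccccc2)cc1OC)=C(/Cc1ccc(OCc2ccccc2)c(OCc2ccccc2)c1)B1OC(C)(C)C(C)(C)O1
F0 | step 3 | none | none
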